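The runs stem from a simulated flask for substances that don't exist; noise was put on by code.

The blue run is the flask to call, with more partner than any earlier run and the amber run's catalyst.

common to all: starting material 0.250 M

| flask | partner | free catalyst | target | time |
|---|---|---|---|---|
| amber | 0.625 M | 5.00 × 10⁻⁴ M |  |  |
| green | 1.20 M | 5.00 × 10⁻⁴ M |  |  |
| grey | 0.625 M | 2.50 × 10⁻⁴ M |  |  |
| red | 0.625 M | 5.00 × 10⁻⁴ M | 0.120 M |  |
| blue | 4.10 M | 5.00 × 10⁻⁴ M |  | 86 h |

- amber run (time / h: [target] / M): 17: 0.015; 34: 0.042; 52: 0.051; 69: 0.058; 86: 0.058
- green run (time / h: [target] / M): 17: 0.029; 34: 0.056; 52: 0.052; 69: 0.062; 86: 0.056
- grey run (time / h: [target] / M): 17: 0.012; 34: 0.025; 52: 0.020; 69: 0.024; 86: 0.025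
- red run (time / h: [target] / M): 17: 0.127; 34: 0.114; 52: 0.106; 69: 0.104; 86: 0.101

(scatter of a reading: 0.004 M)

- reaction order in [partner] at the outset, round the charge of the amber run, defined at two percent of the starting material turned into target
- reaction order in [free catalyst] at the outset, round the charge of the amber run, defined at two percent of the starting material turned into target
- target in the blue run at 86 h, as a share of the starting material charged

- Overall: starting material + partner -> target, with free catalyst as catalyst.
- Constant volume, constant temperature.
- What is held in complexes is read along with the free species.
- "The second partner" is partner.
- An order is taken over about fifteen percent of the charge, up and down.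

The late levels are no equilibrium, because the grey run ends lower than the amber run at the same partner. The red run falls from its charged target, so target is being lost. The green run starts faster than the amber run, yet at 86 h it reads 0.056 M against 0.058 M. I therefore take making and loss to speed up together with partner, and their ratio, a selectivity factor, to stay put. Partner then sets a clock: amber-equivalent time is a run's hours multiplied by its speed over the amber run. The summed early readings of green over amber give me an order in partner of 0.613. Stretched to the blue charge, a risky step, that makes the blue clock 3.17 times faster, and 86 h counts as 272 h. The late grey-to-amber ratio, 0.422, gives me an order in free catalyst of 1.24.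

Now I build the flask. The making step by itself, with the constant 0.00494 h⁻¹ from the amber reading at 34 h, puts blue at 73.9%. Next comes the loss. I read red minus amber as charged target decaying, and its late mean gives me a loss constant of 0.0128 h⁻¹. With both steps, amber at 86 h comes out at 0.0505 M, below the reading. I scale the making constant by that miss and go round once more, which gives 0.00568 h⁻¹. The peak time is the amber-equivalent time at which making and loss of target balance, the logarithm of loss over making divided by their difference: 114 h. Blue's clock runs past it, and I commit to 14.6%.

The forecast differs, with orders of 0.9 in partner and 0.8 in free catalyst, and 23.5% for blue: “Blue should finish quickly at the cap”. That number is what one gets by giving blue the same share as the amber run at that time.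

The flask gives orders of 0.55 in partner and 1.3 in free catalyst, and 16.4% for the blue run at 86 h.

    2 free catalyst ⇌ catalyst dimer, settled at all times (2910 L mol⁻¹)
    catalyst dimer + starting material + partner → target + catalyst dimer (500.4 L² mol⁻² h⁻¹)
    target + partner → side product (0.1487 L mol⁻¹ h⁻¹)
    2 partner ⇌ idle reagent dimer, settled at all times (30.20 L mol⁻¹)

In the blue run, making and loss ran side by side on the free partner beside the idle reagent dimer; at the start that free partner stood 2.69 times the amber run's, and at that start ratio 86 h counts as 231 h against my peak time of 114 h, with target at 16.4%. In the green run, with an early rate ratio over the amber run of 1.4, 86 h counts as 122 h, past that peak time, and target read 0.056 M.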